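**Retrosynthetic overview** (atoms numbered as in the biflavanone: C2/C3/C4/C4a in the 4-methoxyphenyl half, C2''/C3''/C4''/C4a'' in the 4-hydroxyphenyl half; the first half is 2,3-trans, the second 2,3-cis)
1. Target 20 ⇐ penta-O-benzyl ether 19 by global hydrogenolysis; the 4'-OMe group is carried from 4-methoxybenzaldehyde.
2. Key disconnection: the C4–C4a and C4''–C4a'' acyl–aryl bonds, i.e. both pyranone rings C at once, leading back to the open-chain 2,3-bis[aryl(aryloxy)methyl]succinic acid 15; forward, one double intramolecular Friedel–Crafts acylation closes the two rings C.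
3. Enabling feature: each ring A is a 3,5-dioxygenated phenyl ether held on O1; its two carbons ortho to O1 (future C4a and C8) are equivalent, each is ortho/para to all three ring oxygens, and each lies six atoms from the carboxyl carbon, so acylation is fast, regiochemically single-valued and six-membered.
4. 15 ⇐ 1,4-diol 13 (oxidation) ⇐ diol 10 + two aryl bromide 11 (C–O coupling with retention) ⇐ tetrol 9 ⇐ succinyl bis-imide 4 by two auxiliary-controlled aldol reactions: Mg-catalysed anti (sets C2, C3) and boron syn (sets C2'', C3'').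
5. Ring order: rings B (aldehydes) and rings A (aryl bromide) are bought; both rings C are formed together in step 8.

Key step: step 8

Remark: the sense of induction in steps 2 and 3 is taken from the usual chelated (Mg) and open, dipole-minimised (B) enolate models of (S)-4-benzyl-N-acyloxazolidinones; benzyl ethers stand in for the five free phenols.

**Step 1**
Reactants: 1 (S)-4-benzyl-1,3-oxazolidin-2-one (2 equiv); 2 succinyl chloride
Product: 4 1,4-bis[(4S)-4-benzyl-2-oxo-1,3-oxazolidin-3-yl]butane-1,4-dione, via lithium oxazolidinide 3 (not isolated)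
Conditions: n-BuLi, THF, −78 °C; then 2, −78 to 0 °C
Reagents that add atoms: none
Why: N-acylation of the lithiated oxazolidinone by the diacid chloride is the standard entry to N-acyl imides and should give the C2-symmetric bis-imide; no stereocentre is formed.

**Step 2**
Reactants: 4 bis-imide (threefold excess, surplus recovered); 5 4-methoxybenzaldehyde
Product: 6 mono anti-aldol trimethylsilyl ether (C2 S, C3 R)
Conditions: MgCl2 (20 mol%), Et3N, Me3SiCl, EtOAc, 23 °C
Reagents that add atoms: chlorotrimethylsilane, C[Si](C)(C)Cl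
Why: Magnesium-halide-catalysed direct anti-aldol reaction of an N-acyloxazolidinone: the chelated Z-enolate should add to the aldehyde through a boat transition state on the face away from the benzyl group, setting C3 (R) and C2 (S), silylation turns the catalyst over, and the excess of 4 limits bis-addition.

**Step 3**
Reactants: 6 mono anti-aldol silyl ether; 7 4-(benzyloxy)benzaldehyde
Product: 9 tetrol (1S,2S,3R,4S)-4-[4-(benzyloxy)phenyl]-2,3-bis(hydroxymethyl)-1-(4-methoxyphenyl)butane-1,4-diol, via bis-aldol adduct 8 (not isolated)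
Conditions: n-Bu2BOTf, i-Pr2NEt, CH2Cl2, −78 to 0 °C; 7, −78 to 0 °C; pH 7 buffer, MeOH, H2O2, 0 °C; crude: LiBH4, THF, MeOH, 0 to 23 °C; K2CO3, MeOH
Reagents that add atoms: none
Why: Evans boron syn-aldol reaction: only the unbranched imide is enolised (the branched one is shielded by allylic strain) and the boron enolate should react through a chair (Zimmerman–Traxler) transition state under auxiliary control to set C3'' (S) and C2'' (S); LiBH4 then cleaves both imides reductively, any γ-lactone formed from 8 by acyl transfer gives the same tetrol, and the silyl group is removed with base because the 4-alkoxybenzylic carbinols would cyclise in acid.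

**Step 4**
Reactants: 9 tetrol
Product: 10 bis(triisopropylsilyl) ether of the two primary hydroxyl groups
Conditions: i-Pr3SiCl (2.2 equiv), imidazole, CH2Cl2, 0 to 23 °C
Reagents that add atoms: chlorotri(propan-2-yl)silane, CC(C)[Si](Cl)(C(C)C)C(C)C
Why: Selective silylation of primary over hindered secondary benzylic hydroxyl groups by a bulky silyl chloride; the triisopropylsilyl group is chosen because it should not migrate to the neighbouring alkoxide in step 5, and no stereocentre is touched.

**Step 5**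
Reactants: 10 bis-silyl diol; 11 1,3-bis(benzyloxy)-5-bromobenzene (3 equiv)
Product: 12 bis-aryl ether (both benzylic oxygens carry a 3,5-bis(benzyloxy)phenyl group)
Conditions: [Pd(C3H5)Cl]2 (5 mol%), RockPhos (12 mol%), Cs2CO3, toluene, 90 °C
Reagents that add atoms: none
Why: Palladium-catalysed C–O cross-coupling of secondary alcohols with an aryl bromide (Buchwald–Hartwig etherification): the carbinol C–O bonds are not broken, so C2 and C2'' keep their configuration, the bulky biaryl phosphine favours C–O reductive elimination over β-hydride elimination, and the substrate has no carbonyl or acidic C–H that the base could attack.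

**Step 6**
Reactants: 12 bis-aryl ether
Product: 13 1,4-diol (2S,3R)-2,3-bis[aryl(aryloxy)methyl]butane-1,4-diol
Conditions: Bu4NF, THF, 0 to 23 °C
Reagents that add atoms: none
Why: Fluoride-induced cleavage of the two silyl ethers; at this stage the molecule has no base-sensitive group and no stereocentre is affected.

**Step 7**
Reactants: 13 1,4-diol
Product: 15 diacid (2R,3S)-2,3-bis[aryl(aryloxy)methyl]butanedioic acid, via dialdehyde 14 (not isolated)
Conditions: (COCl)2, DMSO, CH2Cl2, −78 °C; i-Pr2NEt, −78 to −40 °C; pH 7 buffer; crude: NaClO2, NaH2PO4, 2-methylbut-2-ene, t-BuOH/H2O, 0 °C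
Reagents that add atoms: sodium chlorite, [Na+].[O-]Cl=O
Why: Swern oxidation followed by Pinnick oxidation: both carbinols are activated before base is added, so no hydroxy aldehyde can close to a lactol, the low temperature and hindered amine should spare the α-stereocentres C3/C3'' and the β-aryloxy groups, and the excess alkene traps HOCl before it chlorinates rings A.

**Step 8**
Reactants: 15 diacid
Product: 19 penta-O-benzyl biflavanone, via cyclic anhydride 16 (not isolated), via keto acid 17 (not isolated), via isomeric keto acid 18 (not isolated)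
Conditions: (CF3CO)2O (6 equiv), CH2Cl2, 0 °C; BF3·OEt2 (10 mol%), 0 °C
Reagents that add atoms: none
Why: (CF3CO)2O dehydrates the diacid to cyclic anhydride 16, whose activated carbonyl is attacked by the ortho carbon of the 3,5-bis(benzyloxy)phenoxy ring of the same half (intramolecular Friedel–Crafts acylation through an arenium ion) to give keto acid 17 or 18, and the freed carboxyl group is reactivated as its mixed trifluoroacetic anhydride and closes the second ring in the same way. The closest known reaction is the acid-mediated cyclisation of 3-aryloxy- and 3-aryl-3-aryloxypropanoic acids to chroman-4-ones and flavanones. Each ring C (through the C4–C4a bond in the 4-methoxyphenyl half and the C4''–C4a'' bond in the other) is closed in a 6-exo-trig mode by attack of the arene on the exocyclic acyl carbon. No stereocentre is created: C2, C3, C3'' and C2'' come unchanged from 15, and the non-basic medium at 0 °C is meant to leave the α-carbons and the benzylic ether carbons configurationally intact. The step needs acylation ortho to O1 in preference to seven-membered closure onto the other ring A, indanone or tetralone closure onto rings B, C-trifluoroacetylation and ionisation of the 4-alkoxybenzylic C–O bonds; the two equivalent, triply oxygen-activated ortho carbons of each ring A, the meta position of the reachable ring B carbons to their alkoxy groups and the six-membered geometry secure the first three, and the mild activation limits the last.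

**Step 9**
Reactants: 19 penta-O-benzyl biflavanone
Product: 20 target (2S,3R,2''S,3''S)-biflavanone
Conditions: H2 (1 atm), 10% Pd/C, EtOAc/MeOH, 23 °C
Reagents that add atoms: none
Why: Hydrogenolysis of the five aryl benzyl ethers over Pd/C under neutral conditions should free the phenols without touching the aryl methyl ether, and the absence of base avoids enolisation at C3/C3'' and ring opening at C2/C2''.

**Compound list**
1 | (S)-4-benzyl-1,3-oxazolidin-2-one | O=C1N[C@@H](Cc2ccccc2)CO1 | starting material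
2 | succinyl chloride (butanedioyl dichloride) | ClC(=O)CCC(=O)Cl | starting material
3 | lithium (S)-4-benzyl-2-oxo-1,3-oxazolidin-3-ide | [Li+].O=C1[N-][C@@H](Cc2ccccc2)CO1 | intermediate (not isolated)
4 | 1,4-bis[(4S)-4-benzyl-2-oxo-1,3-oxazolidin-3-yl]butane-1,4-dione | O=C(CCC(=O)N1[C@@H](Cc2ccccc2)COC1=O)N1[C@@H](Cc2ccccc2)COC1=O | intermediate
5 | 4-methoxybenzaldehyde | COc1ccc(C=O)cc1 | starting material
6 | (2R)-1,4-bis[(4S)-4-benzyl-2-oxo-1,3-oxazolidin-3-yl]-2-[(S)-(4-methoxyphenyl)(trimethylsilyloxy)methyl]butane-1,4-dione | COc1ccc(cc1)[C@@H](O[Si](C)(C)C)[C@H](C(=O)N1[C@@H](Cc2ccccc2)COC1=O)CC(=O)N1[C@@H](Cc2ccccc2)COC1=O | intermediate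
7 | 4-(benzyloxy)benzaldehyde | O=Cc1ccc(OCc2ccccc2)cc1 | starting material
8 | (2R,3S)-1,4-bis[(4S)-4-benzyl-2-oxo-1,3-oxazolidin-3-yl]-2-[(S)-(4-methoxyphenyl)(trimethylsilyloxy)methyl]-3-[(S)-[4-(benzyloxy)phenyl](hydroxy)methyl]butane-1,4-dione | COc1ccc(cc1)[C@@H](O[Si](C)(C)C)[C@H](C(=O)N1[C@@H](Cc2ccccc2)COC1=O)[C@H](C(=O)N1[C@@H](Cc2ccccc2)COC1=O)[C@H](O)c1ccc(OCc2ccccc2)cc1 | intermediate (not isolated)
9 | (1S,2S,3R,4S)-4-[4-(benzyloxy)phenyl]-2,3-bis(hydroxymethyl)-1-(4-methoxyphenyl)butane-1,4-diol | COc1ccc(cc1)[C@@H](O)[C@H](CO)[C@H](CO)[C@H](O)c1ccc(OCc2ccccc2)cc1 | intermediate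
10 | (1S,2S,3R,4S)-4-[4-(benzyloxy)phenyl]-1-(4-methoxyphenyl)-2,3-bis{[tri(propan-2-yl)silyl]oxymethyl}butane-1,4-diol | COc1ccc(cc1)[C@@H](O)[C@H](CO[Si](C(C)C)(C(C)C)C(C)C)[C@H](CO[Si](C(C)C)(C(C)C)C(C)C)[C@H](O)c1ccc(OCc2ccccc2)cc1 | intermediate
11 | 1,3-bis(benzyloxy)-5-bromobenzene | Brc1cc(OCc2ccccc2)cc(OCc2ccccc2)c1 | starting material
12 | (1S,2S,3R,4S)-1,4-bis[3,5-bis(benzyloxy)phenoxy]-4-[4-(benzyloxy)phenyl]-1-(4-methoxyphenyl)-2,3-bis{[tri(propan-2-yl)silyl]oxymethyl}butane | COc1ccc(cc1)[C@@H](Oc1cc(OCc2ccccc2)cc(OCc2ccccc2)c1)[C@H](CO[Si](C(C)C)(C(C)C)C(C)C)[C@H](CO[Si](C(C)C)(C(C)C)C(C)C)[C@H](Oc1cc(OCc2ccccc2)cc(OCc2ccccc2)c1)c1ccc(OCc2ccccc2)cc1 | intermediate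
13 | (2S,3R)-2-[(S)-[3,5-bis(benzyloxy)phenoxy](4-methoxyphenyl)methyl]-3-[(S)-[3,5-bis(benzyloxy)phenoxy][4-(benzyloxy)phenyl]methyl]butane-1,4-diol | COc1ccc(cc1)[C@@H](Oc1cc(OCc2ccccc2)cc(OCc2ccccc2)c1)[C@H](CO)[C@H](CO)[C@H](Oc1cc(OCc2ccccc2)cc(OCc2ccccc2)c1)c1ccc(OCc2ccccc2)cc1 | intermediate
14 | (2R,3S)-2-[(S)-[3,5-bis(benzyloxy)phenoxy](4-methoxyphenyl)methyl]-3-[(S)-[3,5-bis(benzyloxy)phenoxy][4-(benzyloxy)phenyl]methyl]butanedial | COc1ccc(cc1)[C@@H](Oc1cc(OCc2ccccc2)cc(OCc2ccccc2)c1)[C@H](C=O)[C@H](C=O)[C@H](Oc1cc(OCc2ccccc2)cc(OCc2ccccc2)c1)c1ccc(OCc2ccccc2)cc1 | intermediate (not isolated)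
15 | (2R,3S)-2-[(S)-[3,5-bis(benzyloxy)phenoxy](4-methoxyphenyl)methyl]-3-[(S)-[3,5-bis(benzyloxy)phenoxy][4-(benzyloxy)phenyl]methyl]butanedioic acid | COc1ccc(cc1)[C@@H](Oc1cc(OCc2ccccc2)cc(OCc2ccccc2)c1)[C@H](C(=O)O)[C@H](C(=O)O)[C@H](Oc1cc(OCc2ccccc2)cc(OCc2ccccc2)c1)c1ccc(OCc2ccccc2)cc1 | intermediate
16 | (3R,4S)-3-[(S)-[3,5-bis(benzyloxy)phenoxy](4-methoxyphenyl)methyl]-4-[(S)-[3,5-bis(benzyloxy)phenoxy][4-(benzyloxy)phenyl]methyl]oxolane-2,5-dione | COc1ccc(cc1)[C@@H](Oc1cc(OCc2ccccc2)cc(OCc2ccccc2)c1)[C@@H]1C(=O)OC(=O)[C@@H]1[C@H](Oc1cc(OCc2ccccc2)cc(OCc2ccccc2)c1)c1ccc(OCc2ccccc2)cc1 | intermediate (not isolated)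
17 | (2S,3S)-2-[(2S,3R)-5,7-bis(benzyloxy)-2-(4-methoxyphenyl)-4-oxo-3,4-dihydro-2H-chromen-3-yl]-3-[3,5-bis(benzyloxy)phenoxy]-3-[4-(benzyloxy)phenyl]propanoic acid | COc1ccc([C@H]2Oc3cc(OCc4ccccc4)cc(OCc4ccccc4)c3C(=O)[C@@H]2[C@H](C(=O)O)[C@H](Oc2cc(OCc3ccccc3)cc(OCc3ccccc3)c2)c2ccc(OCc3ccccc3)cc2)cc1 | intermediate (not isolated)
18 | (2R,3S)-2-[(2S,3S)-5,7-bis(benzyloxy)-2-[4-(benzyloxy)phenyl]-4-oxo-3,4-dihydro-2H-chromen-3-yl]-3-[3,5-bis(benzyloxy)phenoxy]-3-(4-methoxyphenyl)propanoic acid | COc1ccc(cc1)[C@@H](Oc1cc(OCc2ccccc2)cc(OCc2ccccc2)c1)[C@H](C(=O)O)[C@@H]1C(=O)c2c(OCc3ccccc3)cc(OCc3ccccc3)cc2O[C@@H]1c1ccc(OCc2ccccc2)cc1 | intermediate (not isolated)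
19 | (2S,3R)-5,7-bis(benzyloxy)-3-[(2S,3S)-5,7-bis(benzyloxy)-2-[4-(benzyloxy)phenyl]-4-oxo-3,4-dihydro-2H-chromen-3-yl]-2-(4-methoxyphenyl)-2,3-dihydro-4H-chromen-4-one | COc1ccc([C@H]2Oc3cc(OCc4ccccc4)cc(OCc4ccccc4)c3C(=O)[C@@H]2[C@@H]2C(=O)c3c(OCc4ccccc4)cc(OCc4ccccc4)cc3O[C@@H]2c2ccc(OCc3ccccc3)cc2)cc1 | intermediate
20 | (2S,3R)-5,7-dihydroxy-3-[(2S,3S)-5,7-dihydroxy-2-(4-hydroxyphenyl)-4-oxo-3,4-dihydro-2H-chromen-3-yl]-2-(4-methoxyphenyl)-2,3-dihydro-4H-chromen-4-one | COc1ccc([C@H]2Oc3cc(O)cc(O)c3C(=O)[C@@H]2[C@@H]2C(=O)c3c(O)cc(O)cc3O[C@@H]2c2ccc(O)cc2)cc1 | target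

**Total step count:** 9. **Longest linear sequence:** 9 steps (from 1 and 2 to 20).

**Steps most likely to fail**

Step 5. The two carbinols are secondary, benzylic and flanked by branched carbons, so alkoxide binding to palladium may be slow; the palladium alkoxide may instead undergo β-hydride elimination (aryl ketone and reduced arene) or the reaction may stop after one arylation. Fallback: a Chan–Lam-type oxidative O-arylation, which brings the aryl group in as a nucleophile and forms the C–O bond by reductive elimination from trivalent copper, so that β-hydride elimination is not on the pathway and no strong base is present. It sets out from 10, which would be stirred with [3,5-bis(benzyloxy)phenyl]boronic acid, Cu(OAc)2, pyridine and 4 Å molecular sieves under air in CH2Cl2 at 23 °C, and it comes back to the route at 12; no new compound is made (F0).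

Step 8. Protonation or Lewis-acid ionisation of the 4-alkoxybenzylic C–O bonds (loss of the phenol, γ-lactone formation by the neighbouring carboxyl group, epimerisation at C2/C2'') and enolisation at C3/C3'' may compete when both closures are forced in one acidic flask. Fallback: the two ring closures would be run separately under aprotic activation. It sets out from 15: DCC in CH2Cl2 should give anhydride 16, which is isolated; Sc(OTf)3 (5 mol%) in CH2Cl2/MeNO2 at 0 °C should effect the first acylation to the keto acids 17 and 18; 1-chloro-N,N,2-trimethylprop-1-en-1-amine would convert the remaining carboxyl groups under neutral conditions into the acid chloride of 17 F1 and the acid chloride of 18 F2; SnCl4 with 2,6-di-tert-butyl-4-methylpyridine in CH2Cl2 at −78 °C should then close the second ring, and the sequence comes back to the route at 19.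

Step 9. During the long exposure needed to cleave five benzyl ethers, the benzylic C2–O1 and C2''–O1'' bonds of the flavanone rings may be hydrogenolysed (ring opening to dihydrochalcones) or the ketones reduced. Fallback: Lewis-acid debenzylation in place of hydrogenolysis. It sets out from 19, which would be treated with BCl3 and pentamethylbenzene (cation scavenger) in CH2Cl2 at −78 °C; the unchelated aryl methyl ether should survive at this temperature, and the sequence comes back to the route at 20; no new compound is made (F0).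

**Further compounds**
F0 | step 5 | none | none
F1 | step 8 | (2S,3S)-2-[(2S,3R)-5,7-bis(benzyloxy)-2-(4-methoxyphenyl)-4-oxo-3,4-dihydro-2H-chromen-3-yl]-3-[3,5-bis(benzyloxy)phenoxy]-3-[4-(benzyloxy)phenyl]propanoyl chloride | COc1ccc([C@H]2Oc3cc(OCc4ccccc4)cc(OCc4ccccc4)c3C(=O)[C@@H]2[C@H](C(Cl)=O)[C@H](Oc2cc(OCc3ccccc3)cc(OCc3ccccc3)c2)c2ccc(OCc3ccccc3)cc2)cc1
F2 | step 8 | (2R,3S)-2-[(2S,3S)-5,7-bis(benzyloxy)-2-[4-(benzyloxy)phenyl]-4-oxo-3,4-dihydro-2H-chromen-3-yl]-3-[3,5-bis(benzyloxy)phenoxy]-3-(4-methoxyphenyl)propanoyl chloride | COc1ccc(cc1)[C@@H](Oc1cc(OCc2ccccc2)cc(OCc2ccccc2)c1)[C@H](C(Cl)=O)[C@@H]1C(=O)c2c(OCc3ccccc3)cc(OCc3ccccc3)cc2O[C@@H]1c1ccc(OCc2ccccc2)cc1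
F0 | step 9 | none | none
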